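## The problem

1. The target 16 is (−)-epiafzelechin 3-O-gallate-(4β→6)-(−)-epicatechin 3-O-gallate: two 2,3-cis flavan-3-ol gallates joined by one C–C bond from C4 of the upper heterocycle (ring C: O1, C2, C3, C4, C4a, C8a) to C6' of the lower phloroglucinol ring A'.
2. Ring A' has two free CH positions. Electrophiles prefer C8' (between O7' and O1'); the target needs C6' (between O5' and O7').
3. Upper ring C carries three contiguous stereocentres: the C3 oxygen is cis to the C2 aryl group and trans to the C4–C6' bond, so the two aryl groups are trans. Equilibration does not favour this arrangement, and the lower-unit centres are too remote to help, so C2 has to control C3 and C4.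
4. (−)-Epicatechin 9 supplies the lower unit from the chiral pool. The upper 4'-monohydroxy unit has no such source; de novo routes to it usually pass through the 2,3-trans alcohol and need a redox inversion at C3 and a separate oxidation at C4.
5. The enabling feature: in ring C the C3–O bond (α face) and the C4–C6' bond (β face) are vicinal and anti, and C4 is benzylic to ring A. This is the pattern of an anti opening at C4 of a C3/C4 oxirane lying on the α face. That oxirane follows from a flav-3-ene (C3=C4) by bromination anti to the 2-aryl group and inversion at C3.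
6. Thirteen phenols (air oxidation), the acid-labile interflavan and benzylic C2–O1 bonds, and base-labile esters call for benzyl ethers and a neutral hydrogenolytic end game.

## Retrosynthesis

**16 ⇐ 15.** Thirteen O–benzyl bonds and two aryl C–Br bonds are cut in one hydrogenolysis. Nothing else in 15 is reducible, so all protecting and blocking atoms leave together and no acid or base touches the free polyphenol.

**15 ⇐ 13 + 14.** Both ester C–O bonds are cut. The two acyl groups are identical and both alcohols of 13 are axial secondary 3-hydroxyls, so acid chloride 14 installs both in one operation. Carrying the esters through the union would cost one acylation per unit.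

**13 ⇐ 12 + 11 (key).** The C4–C6' bond is cut, and the C3–O bond is traced back to an oxirane. The neighbouring cuts are worse: closing ring C on a lower-unit aldehyde (C4–C4a or C2–O1) would have to create the trans-2,4-diaryl pattern during ring closure, and cutting inside lower ring C' discards the chiral pool. Epoxide 12 has one controlling centre (C2); the forward reaction must open it at C4 with inversion, using only C6' of 11. The C8' bromine of 11 leaves no other ring-A' carbon, and the C8 bromine of 12 blocks its own most nucleophilic position.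

**12 ⇐ 8 ⇐ 7.** The oxirane C3–O bond, the C3–Br and C4–O bonds and the C8–Br bond are cut back to the C3=C4 alkene of flav-3-ene 7. Direct epoxidation of 7 would place oxygen anti to the 2-aryl group (2,3-trans series). Bromohydrin 8 relays the oxygen to the α face by inversion at C3, and the same bromine reagent caps C8. Compound 7 has a single stereocentre.

**7 ⇐ 4 + 5 (through 6).** The C2–aryl bond is cut. This is the only step that needs an external source of chirality; it joins ring B to an achiral benzopyrylium precursor. Acetal 4 is racemic and boronic acid 5 is commercial.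

**4 ⇐ 2 ⇐ 1 (through 3).** The acetal C–O bond and two benzyl ethers are cut back to commercial 5,7-dihydroxycoumarin 1, which already holds ring A, O1 and C2–C4 at the right oxidation pattern.

**11 ⇐ 10 ⇐ 9.** The C8'–Br and four O–benzyl bonds are cut back to (−)-epicatechin 9. Both lower stereocentres come from the chiral pool and are never touched.

## Roads not taken

**Alternative 1:** The most obvious plan cuts the same C4–C6' bond between two finished flavan-3-ols. Tri-O-benzyl-(−)-epiafzelechin A1 would be oxidised at C4 with a quinone and an alcohol to the 4β-alkoxy ether A2, then coupled with 11 under a Lewis acid. A1 must be made de novo (cinnamylation, asymmetric dihydroxylation, cyclisation to the trans alcohol, oxidation, reduction) before C4 is oxidised separately, roughly twice the number of steps needed to reach 8. C3 is handled three times, and A2 has a free C8 that self-condenses unless capped in a further step. The chosen plan takes C3, C4 and the cap from one alkene and one reagent.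

**Alternative 2:** A biomimetic cut at the flavylium level: the 3-galloyloxyflavylium salt A3 adds 11 at C4 to give the 4-aryl-flav-2-ene A4, and the C2=C3 enol ester is then hydrogenated. A3 is planar, so C4 would be set only by the remote lower-unit centres. Hydrogen must then be delivered to the face occupied by the C4 aryl group to give 2,3-cis-3,4-trans, whereas that group steers a catalyst to the opposite face (all-cis). The chosen plan sets C4 last, anti to a C3 oxygen already in place.

**Alternative 3:** A symmetry-based cut: 12 is opened by C3-symmetric phloroglucinol A5 to the adduct A6, which has only one possible regiochemistry, and lower ring C' is then built onto the oxygen para to the new bond. This needs differentiation of para from ortho hydroxyls and a full de novo epicatechin synthesis (at least six steps, including a C3' inversion) on the most advanced intermediate. It also ignores that 9 provides those atoms and centres directly. One bromine at C8' gives the same regiochemical certainty in one step and leaves with the benzyl groups.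

Key step: step 7

Assumption: α denotes the face of ring C that carries the 2-aryl group (both units) and β the opposite face; the antipode of the step-3 catalyst is the one that delivers (2S)-7, to be fixed in a trial run.

## Route

Step 1
Reactants: 1 5,7-dihydroxycoumarin
Product: 2 5,7-bis(benzyloxy)coumarin
Conditions: BnBr (2.4 equiv), K2CO3, DMF, 60 °C
Reagents that add atoms: benzyl bromide, BrCc1ccccc1
Why: Williamson etherification of both phenols; the lactone is inert to carbonate and no stereocentre is present.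

Step 2
Reactants: 2 5,7-bis(benzyloxy)coumarin
Product: 4 5,7-bis(benzyloxy)-2-ethoxy-2H-chromene (racemic), via lactol 3 (not isolated)
Conditions: DIBAL-H (1.1 equiv), CH2Cl2, −78 °C, Rochelle salt work-up; then EtOH, PPTS (cat.), rt
Reagents that add atoms: ethanol, CCO
Why: DIBAL-H half-reduction of the lactone stops at the 2H-chromen-2-ol, which ionises under mild acid to the 5,7-dialkoxybenzopyrylium ion and is trapped by ethanol (acetalisation); the acetal centre is racemic and is erased in step 3.

Step 3
Reactants: 4 5,7-bis(benzyloxy)-2-ethoxy-2H-chromene; 5 [4-(benzyloxy)phenyl]boronic acid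
Product: 7 (2S)-5,7-bis(benzyloxy)-2-[4-(benzyloxy)phenyl]-2H-chromene, via diethyl boronate 6 (not isolated)
Conditions: 5, EtOH, 4 Å MS, toluene, then evaporate; 4, chiral tartaric-acid-derived amide diol acid (10 mol %), Ce(OTf)4 (9 mol %), EtOAc, −20 °C
Reagents that add atoms: none
Why: Enantioselective Petasis-type addition of a boronate to a chromene acetal: the lanthanide triflate ionises 4 to an achiral benzopyrylium ion and the aryl group is delivered to C2 from boron bound to the chiral diol acid, so the catalyst sets C2 (S, aryl α). Any minor enantiomer later becomes a diastereomer of 13 and can be removed by chromatography.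

Step 4
Reactants: 7 (2S)-5,7-bis(benzyloxy)-2-[4-(benzyloxy)phenyl]-2H-chromene
Product: 8 (2R,3S,4R)-5,7-bis(benzyloxy)-2-[4-(benzyloxy)phenyl]-3,8-dibromochroman-4-ol (2-aryl α, 3-Br β, 4-OH α)
Conditions: NBS (2.05 equiv, two portions), THF/H2O 4:1, 0 °C to rt, dark
Reagents that add atoms: N-bromosuccinimide, O=C1CCC(=O)N1Br; water, O
Why: Bromohydrin formation on the electron-rich styrene-type C3=C4 bond: Br+ should add to C3 anti to the 2-aryl group and water to the benzylic C4 trans to bromine (Markovnikov, anti addition), giving the all-equatorial 2,3-trans-3,4-trans isomer. The second equivalent brominates ring A at C8, the position NBS selects in 5,7-di-O-benzylflavans, which caps the future electrophile.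

Step 5
Reactants: 9 (−)-epicatechin
Product: 10 5,7,3',4'-tetra-O-benzyl-(−)-epicatechin
Conditions: BnBr (4.4 equiv), K2CO3, DMF, 0 °C to rt
Reagents that add atoms: benzyl bromide, BrCc1ccccc1
Why: Williamson etherification of the four phenols; the aliphatic 3-OH is not deprotonated by carbonate and the short, cold reaction avoids base-induced C2 epimerisation.

Step 6
Reactants: 10 5,7,3',4'-tetra-O-benzyl-(−)-epicatechin
Product: 11 8-bromo-5,7,3',4'-tetra-O-benzyl-(−)-epicatechin
Conditions: NBS (1.0 equiv), CH2Cl2, −78 to 0 °C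
Reagents that add atoms: N-bromosuccinimide, O=C1CCC(=O)N1Br
Why: Electrophilic aromatic bromination at C8, the less hindered ring-A position between O7 and O1, leaves C6 as the only free ring-A carbon; no stereocentre is touched.

Step 7
Reactants: 8 (2R,3S,4R)-5,7-bis(benzyloxy)-2-[4-(benzyloxy)phenyl]-3,8-dibromochroman-4-ol; 11 8-bromo-5,7,3',4'-tetra-O-benzyl-(−)-epicatechin
Product: 13 8-bromo-5,7,4'-tri-O-benzyl-(−)-epiafzelechin-(4β→6)-[8-bromo-5,7,3',4'-tetra-O-benzyl-(−)-epicatechin] (both 3-hydroxyls free), via epoxide 12 (not isolated)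
Conditions: 8, NaH, THF, 0 °C; filter, evaporate cold; add slowly to 11 (2.5 equiv), BF3·OEt2 (0.5 equiv), 4 Å MS, CH2Cl2, −78 to −30 °C; Et3N quench
Reagents that add atoms: none
Why: The C4 alkoxide of 8 displaces bromide from C3 through the ring-flipped trans-diaxial conformer (3-exo-tet SN2, inversion), so oxirane 12 lies on the α face, cis to the 2-aryl group, as 3-bromochroman-4-ols give chromene oxides. BF3 then opens the benzylic C4–O bond, which is weakened by O1, 5-OBn and 7-OBn, to a cation or tight ion pair whose α face is screened by the C3–O–BF3 group and the 2-aryl group. C6' of 11 attacks C4 from the β face and loses its proton; this is a Friedel–Crafts alkylation by a benzylic epoxide, and the cation is the one flavan-3,4-diols form in their acid condensations with flavan-3-ols. C3 (O α) is fixed by inversion of the C3–Br bond that step 4 set anti to the 2-aryl group; C4 (aryl β) is fixed by anti, trans-diaxial opening relative to C3–O; C2 is untouched and controls both. Site selectivity on 11 is secured by the C8' bromine, ring B and the benzyl rings being far less nucleophilic. Any 3-O-alkylation is reversible under BF3 and should drain to the C–C product. Self-condensation is limited because C8 of 12 is brominated and its C6–H competes only statistically, which the excess of 11 and inverse addition answer.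

Step 8
Reactants: 13 dimer diol; 14 3,4,5-tris(benzyloxy)benzoyl chloride
Product: 15 3,3'-bis-O-[3,4,5-tris(benzyloxy)benzoate] of 13
Conditions: 14 (5 equiv), DMAP, Et3N, CH2Cl2, rt to 40 °C
Reagents that add atoms: none
Why: DMAP-catalysed acyl transfer (Steglich-type) to both axial secondary alcohols; the bond formed is acyl–O, so C3 and C3' keep their configuration, and the ester sits too far from C2 and C4 to disturb them.

Step 9
Reactants: 15 bis-gallate
Product: 16 (−)-epiafzelechin 3-O-gallate-(4β→6)-(−)-epicatechin 3-O-gallate (CNP0169607.1)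
Conditions: H2 (1 atm), 20 % Pd(OH)2/C, Et3N (2.2 equiv), THF/MeOH/H2O, rt; filter under Ar, lyophilise, Sephadex LH-20
Reagents that add atoms: none
Why: Palladium-catalysed hydrogenolysis cleaves the thirteen benzyl ethers and both aryl C–Br bonds. The amine, used only in the amount of HBr released, keeps the medium neutral so the interflavan bond, the benzylic C2–O bonds and the aryl esters survive; no stereocentre is involved.

## Compound list

1 | 5,7-dihydroxycoumarin | O=C1C=Cc2c(O)cc(O)cc2O1 | starting material
2 | 5,7-bis(benzyloxy)coumarin | O=C1C=Cc2c(OCc3ccccc3)cc(OCc3ccccc3)cc2O1 | intermediate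
3 | 5,7-bis(benzyloxy)-2H-chromen-2-ol (lactol, racemic) | OC1C=Cc2c(OCc3ccccc3)cc(OCc3ccccc3)cc2O1 | intermediate (not isolated)
4 | 5,7-bis(benzyloxy)-2-ethoxy-2H-chromene (racemic) | CCOC1C=Cc2c(OCc3ccccc3)cc(OCc3ccccc3)cc2O1 | intermediate
5 | [4-(benzyloxy)phenyl]boronic acid | OB(O)c1ccc(OCc2ccccc2)cc1 | starting material
6 | diethyl [4-(benzyloxy)phenyl]boronate | CCOB(OCC)c1ccc(OCc2ccccc2)cc1 | intermediate (not isolated)
7 | (2S)-5,7-bis(benzyloxy)-2-[4-(benzyloxy)phenyl]-2H-chromene | C1=Cc2c(OCc3ccccc3)cc(OCc3ccccc3)cc2O[C@@H]1c1ccc(OCc2ccccc2)cc1 | intermediate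
8 | (2R,3S,4R)-5,7-bis(benzyloxy)-2-[4-(benzyloxy)phenyl]-3,8-dibromochroman-4-ol | Br[C@H]1[C@H](O)c2c(OCc3ccccc3)cc(OCc3ccccc3)c(Br)c2O[C@@H]1c1ccc(OCc2ccccc2)cc1 | intermediate
9 | (−)-epicatechin, (2R,3R) | O[C@@H]1Cc2c(O)cc(O)cc2O[C@@H]1c1ccc(O)c(O)c1 | starting material
10 | 5,7,3',4'-tetra-O-benzyl-(−)-epicatechin | O[C@@H]1Cc2c(OCc3ccccc3)cc(OCc3ccccc3)cc2O[C@@H]1c1ccc(OCc2ccccc2)c(OCc2ccccc2)c1 | intermediate
11 | 8-bromo-5,7,3',4'-tetra-O-benzyl-(−)-epicatechin | O[C@@H]1Cc2c(OCc3ccccc3)cc(OCc3ccccc3)c(Br)c2O[C@@H]1c1ccc(OCc2ccccc2)c(OCc2ccccc2)c1 | intermediate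
12 | (2R,3R,4R)-5,7-bis(benzyloxy)-2-[4-(benzyloxy)phenyl]-8-bromo-3,4-epoxychroman (oxirane oxygen α, cis to the 2-aryl group) | O1[C@@H]2[C@H]1c1c(OCc3ccccc3)cc(OCc3ccccc3)c(Br)c1O[C@@H]2c1ccc(OCc2ccccc2)cc1 | intermediate (not isolated)
13 | 8-bromo-5,7,4'-tri-O-benzyl-(−)-epiafzelechin-(4β→6)-[8-bromo-5,7,3',4'-tetra-O-benzyl-(−)-epicatechin], both 3-hydroxyls free | O[C@@H]1[C@@H](c2c(OCc4ccccc4)c(Br)c3c(c2OCc2ccccc2)C[C@@H](O)[C@@H](c2ccc(OCc4ccccc4)c(OCc4ccccc4)c2)O3)c2c(OCc3ccccc3)cc(OCc3ccccc3)c(Br)c2O[C@@H]1c1ccc(OCc2ccccc2)cc1 | intermediate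
14 | 3,4,5-tris(benzyloxy)benzoyl chloride | O=C(Cl)c1cc(OCc2ccccc2)c(OCc2ccccc2)c(OCc2ccccc2)c1 | starting material
15 | 3,3'-bis-O-[3,4,5-tris(benzyloxy)benzoate] of 13 | O=C(O[C@@H]1[C@@H](c2c(OCc4ccccc4)c(Br)c3c(c2OCc2ccccc2)C[C@@H](OC(=O)c2cc(OCc4ccccc4)c(OCc4ccccc4)c(OCc4ccccc4)c2)[C@@H](c2ccc(OCc4ccccc4)c(OCc4ccccc4)c2)O3)c2c(OCc3ccccc3)cc(OCc3ccccc3)c(Br)c2O[C@@H]1c1ccc(OCc2ccccc2)cc1)c1cc(OCc2ccccc2)c(OCc2ccccc2)c(OCc2ccccc2)c1 | intermediate
16 | (−)-epiafzelechin 3-O-gallate-(4β→6)-(−)-epicatechin 3-O-gallate (CNP0169607.1) | O=C(O[C@@H]1[C@@H](c2c(O)cc3c(c2O)C[C@@H](OC(=O)c2cc(O)c(O)c(O)c2)[C@@H](c2ccc(O)c(O)c2)O3)c2c(O)cc(O)cc2O[C@@H]1c1ccc(O)cc1)c1cc(O)c(O)c(O)c1 | target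

## Step count and risk

Total: 9 steps. Longest linear sequence: 7 steps (1, 2, 3, 4, 7, 8, 9, starting from 1).

**Step 7 (key).** After ionisation, the C4 cation carrying a boron-bound 3-alkoxide may undergo a 1,2-hydride shift to the flavan-3-one. It may also be captured by a ring-A CH of a second molecule of 12 or of 13 faster than by the crowded C6' of 11, leading to oligomerisation. The fallback sets out from 8 and 11 and returns at 15. Treating 8 with K2CO3 in MeOH forms the same oxirane, which methanol opens in situ at C4 to the stable 5,7,4'-tri-O-benzyl-8-bromo-4β-methoxy-(−)-epiafzelechin F1. Acylation with 14 (DMAP, Et3N) gives its 3-O-[3,4,5-tris(benzyloxy)benzoate] F2, and 11 is acylated likewise to 8-bromo-5,7,3',4'-tetra-O-benzyl-(−)-epicatechin 3-O-[3,4,5-tris(benzyloxy)benzoate] F3. F2 and F3 are then joined with TMSOTf in CH2Cl2 at −40 °C, the classical Lewis-acid coupling of a 4-alkoxyflavan. The 3-O-acyl group bridges C3 and C4 on the α face as a dioxolanylium ion, which blocks the hydride shift, leaves no free hydroxyl and directs C6' to the β face, giving 15 directly.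

**Step 3.** The 5,7-dialkoxybenzopyrylium ion is strongly stabilised, so aryl transfer may be slow, background (racemic) addition may erode the enantiomeric purity, and 7 may racemise by reversible C2–O1 ionisation. The fallback sets out from 5 and returns at 7. Commercial 5,7-dihydroxy-4H-chromen-4-one F4 is benzylated to 5,7-bis(benzyloxy)-4H-chromen-4-one F5. Rhodium-catalysed asymmetric 1,4-addition of 5 (Hayashi–Miyaura reaction, chiral bisphosphine) gives (2S)-5,7-bis(benzyloxy)-2-[4-(benzyloxy)phenyl]chroman-4-one F6. NaBH4 reduces it to (2S,4S)-5,7-bis(benzyloxy)-2-[4-(benzyloxy)phenyl]chroman-4-ol F7, whose mesylate (MsCl, Et3N, 0 °C) ionises and eliminates under the basic conditions to 7.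

**Step 4.** The bromine reagent may lose chemoselectivity: nuclear bromination may spread to C6 or ring B, the benzylic alcohol may be oxidised, or part of the Br+ may add syn to the aryl group. The fallback sets out from 7 and returns at 13. One equivalent of NBS in aqueous THF gives only (2R,3S,4R)-5,7-bis(benzyloxy)-2-[4-(benzyloxy)phenyl]-3-bromochroman-4-ol F8. K2CO3 in MeOH converts it into the robust 5,7,4'-tri-O-benzyl-4β-methoxy-(−)-epiafzelechin F9, which can be purified and then brominated at C8 under the conditions of step 6 to give F1 (see step 7). F1 and 11 (2.5 equiv) with TMSOTf give 13.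

**Step 8.** The upper axial 3-hydroxyl, wedged between the 2-aryl group and the C4 substituent, may acylate incompletely and leave a mono-ester. The fallback sets out from 8 (through F1 and F2 as under step 7) and 11 and returns at 15. F2, in which the hindered ester was made on the monomer, is coupled with 11 itself (TMSOTf) to give the dimer with the upper 3-O-gallate in place and the lower 3'-hydroxyl free, F10. Acylation of this unhindered alcohol with 14 gives 15.

## Further compounds

F1 | step 7 | 5,7,4'-tri-O-benzyl-8-bromo-4β-methoxy-(−)-epiafzelechin, (2R,3R,4S) | O[C@@H]1[C@@H](OC)c2c(OCc3ccccc3)cc(OCc3ccccc3)c(Br)c2O[C@@H]1c1ccc(OCc2ccccc2)cc1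
F2 | step 7 | 3-O-[3,4,5-tris(benzyloxy)benzoate] of F1 | O=C(O[C@@H]1[C@@H](OC)c2c(OCc3ccccc3)cc(OCc3ccccc3)c(Br)c2O[C@@H]1c1ccc(OCc2ccccc2)cc1)c1cc(OCc2ccccc2)c(OCc2ccccc2)c(OCc2ccccc2)c1
F3 | step 7 | 8-bromo-5,7,3',4'-tetra-O-benzyl-(−)-epicatechin 3-O-[3,4,5-tris(benzyloxy)benzoate] | O=C(O[C@@H]1Cc2c(OCc3ccccc3)cc(OCc3ccccc3)c(Br)c2O[C@@H]1c1ccc(OCc2ccccc2)c(OCc2ccccc2)c1)c1cc(OCc2ccccc2)c(OCc2ccccc2)c(OCc2ccccc2)c1
F4 | step 3 | 5,7-dihydroxy-4H-chromen-4-one (commercial) | O=c1ccoc2cc(O)cc(O)c12
F5 | step 3 | 5,7-bis(benzyloxy)-4H-chromen-4-one | O=c1ccoc2cc(OCc3ccccc3)cc(OCc3ccccc3)c12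
F6 | step 3 | (2S)-5,7-bis(benzyloxy)-2-[4-(benzyloxy)phenyl]chroman-4-one | O=C1C[C@@H](c2ccc(OCc3ccccc3)cc2)Oc2cc(OCc3ccccc3)cc(OCc3ccccc3)c21
F7 | step 3 | (2S,4S)-5,7-bis(benzyloxy)-2-[4-(benzyloxy)phenyl]chroman-4-ol | O[C@H]1C[C@@H](c2ccc(OCc3ccccc3)cc2)Oc2cc(OCc3ccccc3)cc(OCc3ccccc3)c21
F8 | step 4 | (2R,3S,4R)-5,7-bis(benzyloxy)-2-[4-(benzyloxy)phenyl]-3-bromochroman-4-ol | Br[C@H]1[C@H](O)c2c(OCc3ccccc3)cc(OCc3ccccc3)cc2O[C@@H]1c1ccc(OCc2ccccc2)cc1
F9 | step 4 | 5,7,4'-tri-O-benzyl-4β-methoxy-(−)-epiafzelechin, (2R,3R,4S) | O[C@@H]1[C@@H](OC)c2c(OCc3ccccc3)cc(OCc3ccccc3)cc2O[C@@H]1c1ccc(OCc2ccccc2)cc1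
F10 | step 8 | 13 carrying the 3,4,5-tris(benzyloxy)benzoate only at the upper O3 (lower 3'-OH free) | O=C(O[C@@H]1[C@@H](c2c(OCc4ccccc4)c(Br)c3c(c2OCc2ccccc2)C[C@@H](O)[C@@H](c2ccc(OCc4ccccc4)c(OCc4ccccc4)c2)O3)c2c(OCc3ccccc3)cc(OCc3ccccc3)c(Br)c2O[C@@H]1c1ccc(OCc2ccccc2)cc1)c1cc(OCc2ccccc2)c(OCc2ccccc2)c(OCc2ccccc2)c1
A1 | alternative 1 | 5,7,4'-tri-O-benzyl-(−)-epiafzelechin | O[C@@H]1Cc2c(OCc3ccccc3)cc(OCc3ccccc3)cc2O[C@@H]1c1ccc(OCc2ccccc2)cc1
A2 | alternative 1 | 5,7,4'-tri-O-benzyl-4β-(2-ethoxyethoxy)-(−)-epiafzelechin | O[C@@H]1[C@@H](OCCOCC)c2c(OCc3ccccc3)cc(OCc3ccccc3)cc2O[C@@H]1c1ccc(OCc2ccccc2)cc1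
A3 | alternative 2 | 5,7-bis(benzyloxy)-2-[4-(benzyloxy)phenyl]-3-[3,4,5-tris(benzyloxy)benzoyloxy]chromenylium triflate | O=C(Oc1cc2c(OCc3ccccc3)cc(OCc3ccccc3)cc2[o+]c1-c1ccc(OCc2ccccc2)cc1)c1cc(OCc2ccccc2)c(OCc2ccccc2)c(OCc2ccccc2)c1.[O-]S(=O)(=O)C(F)(F)F
A4 | alternative 2 | 4-aryl-flav-2-ene adduct of A3 with 11 (C4 configuration undefined) | O=C(OC1=C(c2ccc(OCc3ccccc3)cc2)Oc2cc(OCc3ccccc3)cc(OCc3ccccc3)c2C1c1c(OCc2ccccc2)c(Br)c2c(c1OCc1ccccc1)C[C@@H](O)[C@@H](c1ccc(OCc3ccccc3)c(OCc3ccccc3)c1)O2)c1cc(OCc2ccccc2)c(OCc2ccccc2)c(OCc2ccccc2)c1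
A5 | alternative 3 | phloroglucinol | Oc1cc(O)cc(O)c1
A6 | alternative 3 | 8-bromo-5,7,4'-tri-O-benzyl-(−)-epiafzelechin-(4β→2)-phloroglucinol | O[C@@H]1[C@@H](c2c(O)cc(O)cc2O)c2c(OCc3ccccc3)cc(OCc3ccccc3)c(Br)c2O[C@@H]1c1ccc(OCc2ccccc2)cc1
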